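**Plan**
Ring D is labelled D1 (acyl), D2 (OH), D3 (CH2 bridge), D4 (OMe), D5 (CH3), D6 (OH); rings A/C/B are the flavonol and ring E is the 4-hydroxyphenyl group.
Retrosynthesis cuts first the five O–benzyl bonds, then D1–C(=O) and D6–O together, then the C8–CH2(D3) bond (Negishi coupling).
The feature that allows the double cut: the acyl carbon on D1 and the phenolic oxygen on D6 are ortho neighbours and are together the RC(=O)– and –OH halves of phloretic acid, which can be delivered across a D1≡D6 aryne steered by the D2 alkoxy group.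
Forward, ring D is built from 2,4,6-trihydroxybenzaldehyde (its symmetry settles the O-differentiation, its formyl carbon becomes the D5 methyl) and taken to the ortho-silylaryl triflate benzylic chloride as a small fragment, so that no organolithium meets the flavone.
The pieces are then joined in the order D3–CH2–C8 (to 8-iodo-tri-O-benzylkaempferide), acyl/OH insertion with O-benzylphloretic acid, global hydrogenolysis; no ring is formed anywhere (rings A, B, C, E are bought).
The target has no stereocentre, so no stereochemistry has to be set.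

Key step: step 12

Remark: 2,4,6-trihydroxybenzaldehyde, kaempferide and phloretic acid are assumed to be purchased; all structures are achiral, so the SMILES carry no stereodescriptors.

**Route**

Step 1
Reactants: 1 2,4,6-trihydroxybenzaldehyde
Product: 2 4-(benzyloxy)-2,6-dihydroxybenzaldehyde
Conditions: BnBr (1.0 equiv), NaHCO3, KI (cat.), MeCN, reflux
Reagents that add atoms: benzyl bromide, BrCc1ccccc1
Why: Williamson etherification in which the 4-OH, para to the formyl group and not hydrogen-bonded, is the most acidic hydroxyl and should be alkylated ahead of the two chelated ortho hydroxyls when only a weak base and one equivalent of halide are used.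

Step 2
Reactants: 2 4-(benzyloxy)-2,6-dihydroxybenzaldehyde
Product: 3 4-(benzyloxy)-2-hydroxy-6-methoxybenzaldehyde
Conditions: MeI (1.1 equiv), K2CO3, acetone, reflux
Reagents that add atoms: iodomethane, CI
Why: Williamson methylation of a symmetric substrate, so either ortho hydroxyl gives the same product, and the remaining hydroxyl, held in a hydrogen bond to the aldehyde, should resist a second methylation under these mild conditions.

Step 3
Reactants: 3 4-(benzyloxy)-2-hydroxy-6-methoxybenzaldehyde
Product: 4 4-(benzyloxy)-3-bromo-2-hydroxy-6-methoxybenzaldehyde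
Conditions: NBS (1.0 equiv), CH2Cl2, 0 °C
Reagents that add atoms: N-bromosuccinimide, O=C1CCC(=O)N1Br
Why: Electrophilic aromatic bromination directed by the chelated phenol to its free ortho carbon (the future D1), which is also less crowded than the carbon lying between two alkoxy groups, as in the ortho-halogenation of related 2-hydroxy-4,6-dialkoxyaryl carbonyl compounds.

Step 4
Reactants: 4 4-(benzyloxy)-3-bromo-2-hydroxy-6-methoxybenzaldehyde
Product: 6 3-(benzyloxy)-2-bromo-5-methoxy-6-methylphenol, via ethyl aryl carbonate 5 (not isolated)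
Conditions: ClCO2Et, Et3N, THF, 0 °C; then NaBH4, THF/H2O, 0 °C to rt
Reagents that add atoms: none
Why: Reductive deoxygenation of an ortho-hydroxybenzaldehyde through its carbonate, in which hydride reduction, carbonate transfer to the benzylic alkoxide and loss of ethyl carbonate give an ortho-quinone methide that takes up a second hydride, turning the formyl carbon into the D5 methyl without touching the aryl bromide or the benzyl ether.

Step 5
Reactants: 6 3-(benzyloxy)-2-bromo-5-methoxy-6-methylphenol
Product: 7 3-(benzyloxy)-2-bromo-4-[(dimethylamino)methyl]-5-methoxy-6-methylphenol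
Conditions: Me2N=CH2+ I− (Eschenmoser's salt), K2CO3, CH2Cl2, rt
Reagents that add atoms: dimethyl(methylidene)ammonium iodide, C=[N+](C)C.[I-]
Why: Phenolic Mannich reaction in which both ortho positions of the phenol are blocked (Br and CH3), so the iminium ion can only attack the para carbon (future D3), itself activated by the flanking benzyloxy and methoxy groups.

Step 6
Reactants: 7 3-(benzyloxy)-2-bromo-4-[(dimethylamino)methyl]-5-methoxy-6-methylphenol
Product: 10 3-(benzyloxy)-4-[(dimethylamino)methyl]-5-methoxy-6-methyl-2-(trimethylsilyl)phenyl trifluoromethanesulfonate, via aryl trimethylsilyl ether 8 (not isolated), via lithium 2-silylphenoxide 9 (not isolated)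
Conditions: (Me3Si)2NH, THF, 65 °C, then evaporation; n-BuLi (1.1 equiv), THF, −78 °C; PhNTf2, −78 °C to rt; aq. NH4Cl
Reagents that add atoms: hexamethyldisilazane, C[Si](C)(C)N[Si](C)(C)C; N-phenylbis(trifluoromethanesulfonimide), FC(F)(F)S(=O)(=O)N(c1ccccc1)S(=O)(=O)C(F)(F)F
Why: The standard one-flask route to ortho-silylaryl triflates (O-silylation, bromine–lithium exchange, retro-Brook 1,3 O-to-C silyl shift, triflation of the phenoxide), in which exchange at −78 °C should outrun deprotonation of the benzyl ether and PhNTf2 is chosen so that the tertiary amine is not attacked.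

Step 7
Reactants: 10 3-(benzyloxy)-4-[(dimethylamino)methyl]-5-methoxy-6-methyl-2-(trimethylsilyl)phenyl trifluoromethanesulfonate
Product: 11 3-(benzyloxy)-4-(chloromethyl)-5-methoxy-6-methyl-2-(trimethylsilyl)phenyl trifluoromethanesulfonate
Conditions: ClCO2Et, CH2Cl2, 0 °C to rt
Reagents that add atoms: ethyl chloroformate, CCOC(=O)Cl
Why: von Braun-type dealkylative chlorination, in which N-acylation gives an acylammonium ion whose electron-rich benzylic C–N bond is cleaved by chloride, under conditions free of fluoride and strong acid so that the silyl triflate survives.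

Step 8
Reactants: 12 kaempferide (3,5,7-trihydroxy-2-(4-methoxyphenyl)-4H-chromen-4-one)
Product: 13 3,5,7-tris(benzyloxy)-2-(4-methoxyphenyl)-4H-chromen-4-one
Conditions: BnBr (4 equiv), K2CO3, DMF, 80 °C
Reagents that add atoms: benzyl bromide, BrCc1ccccc1
Why: Exhaustive Williamson benzylation, with excess halide and heat in DMF to bring in the chelated 5-OH as well.

Step 9
Reactants: 13 3,5,7-tris(benzyloxy)-2-(4-methoxyphenyl)-4H-chromen-4-one
Product: 14 3,5,7-tris(benzyloxy)-8-iodo-2-(4-methoxyphenyl)-4H-chromen-4-one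
Conditions: I2 (1.0 equiv), CF3CO2Ag, CH2Cl2, 0 °C to rt, dark
Reagents that add atoms: iodine, II
Why: Electrophilic aromatic iodination with the iodine/silver trifluoroacetate couple, for which fully O-alkylated 5,7-dioxygenated flavones are expected to react at C8, while ring B is deactivated by conjugation with the pyranone.

Step 10
Reactants: 15 phloretic acid (3-(4-hydroxyphenyl)propanoic acid)
Product: 16 3-[4-(benzyloxy)phenyl]propanoic acid
Conditions: BnBr (1.2 equiv), NaOH (2.5 equiv), EtOH/H2O, reflux; then aq. HCl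
Reagents that add atoms: benzyl bromide, BrCc1ccccc1
Why: Williamson etherification of the phenoxide in aqueous base, where any benzyl ester formed is saponified in the same pot, so acidification should give the O-benzyl acid.

Step 11
Reactants: 11 3-(benzyloxy)-4-(chloromethyl)-5-methoxy-6-methyl-2-(trimethylsilyl)phenyl trifluoromethanesulfonate; 14 3,5,7-tris(benzyloxy)-8-iodo-2-(4-methoxyphenyl)-4H-chromen-4-one
Product: 18 3-(benzyloxy)-5-methoxy-6-methyl-4-{[3,5,7-tris(benzyloxy)-2-(4-methoxyphenyl)-4-oxo-4H-chromen-8-yl]methyl}-2-(trimethylsilyl)phenyl trifluoromethanesulfonate, via benzylzinc chloride 17 (not isolated)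
Conditions: Zn dust, LiCl, THF, 25 °C; then 14, Pd(OAc)2 (2 mol %), SPhos (4 mol %), THF, 25–40 °C
Reagents that add atoms: none
Why: Negishi cross-coupling, in which LiCl-assisted zinc insertion into the benzylic C–Cl bond is followed by coupling on zerovalent palladium that should undergo oxidative addition at the aryl iodide of 14 far faster than at the doubly ortho-substituted aryl triflate, while the organozinc leaves the triflate, the C–Si bond and the pyranone alone.

Step 12
Reactants: 18 3-(benzyloxy)-5-methoxy-6-methyl-4-{[3,5,7-tris(benzyloxy)-2-(4-methoxyphenyl)-4-oxo-4H-chromen-8-yl]methyl}-2-(trimethylsilyl)phenyl trifluoromethanesulfonate; 16 3-[4-(benzyloxy)phenyl]propanoic acid (1.5 equiv)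
Product: 20 1-{2-(benzyloxy)-6-hydroxy-4-methoxy-5-methyl-3-{[3,5,7-tris(benzyloxy)-2-(4-methoxyphenyl)-4-oxo-4H-chromen-8-yl]methyl}phenyl}-3-[4-(benzyloxy)phenyl]propan-1-one, via aryne 19 (not isolated)
Conditions: CsF (4 equiv), THF, 125 °C, sealed tube
Reagents that add atoms: none
Why: Fluoride attacks silicon in 18 and triflate departs from the neighbouring carbon to release aryne 19 (D1≡D6); the cesium carboxylate of 16 adds through oxygen to D6, the D1 aryl anion so formed attacks the ester carbonyl just created, and the strained four-membered alkoxide opens to the D6 phenoxide and the D1 ketone. The closest known reaction type is the CsF-mediated insertion of arynes from ortho-silylaryl triflates into the C–O bond of aliphatic carboxylic acids to give ortho-hydroxyaryl ketones, applied here to a pentasubstituted aryne. No ring is closed and no stereocentre is formed. The selectivity required is regiochemical (oxygen to D6, carbon to D1) and it rests on the D2 benzyloxy group, whose electron-withdrawing σ-effect bends the triple bond unsymmetrically, making D6 the more electrophilic terminus and placing the incipient carbanion on D1 where the adjacent C–O bond stabilises it; the D5 methyl adds only modest steric resistance to a small oxygen nucleophile. Heating at 125 °C is meant to favour intramolecular acyl transfer over protonation of the aryl anion, and the product is then parked as a chelated phenoxide that should not react further.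

Step 13
Reactants: 20 1-{2-(benzyloxy)-6-hydroxy-4-methoxy-5-methyl-3-{[3,5,7-tris(benzyloxy)-2-(4-methoxyphenyl)-4-oxo-4H-chromen-8-yl]methyl}phenyl}-3-[4-(benzyloxy)phenyl]propan-1-one
Product: 21 4'''-hydroxytrianguletin (8-{[2,4-dihydroxy-3-[3-(4-hydroxyphenyl)propanoyl]-6-methoxy-5-methylphenyl]methyl}-3,5,7-trihydroxy-2-(4-methoxyphenyl)-4H-chromen-4-one)
Conditions: H2 (1 atm), 10% Pd/C, THF/MeOH, rt
Reagents that add atoms: none
Why: Catalytic hydrogenolysis of the five benzyl ethers, under which the chelated, doubly ortho-substituted aryl ketone and the flavonol C2=C3 bond are not expected to be reduced at atmospheric pressure.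

**Compound list**
1 | 2,4,6-trihydroxybenzaldehyde | O=Cc1c(O)cc(O)cc1O | starting material
2 | 4-(benzyloxy)-2,6-dihydroxybenzaldehyde | O=Cc1c(O)cc(OCc2ccccc2)cc1O | intermediate
3 | 4-(benzyloxy)-2-hydroxy-6-methoxybenzaldehyde | COc1cc(OCc2ccccc2)cc(O)c1C=O | intermediate
4 | 4-(benzyloxy)-3-bromo-2-hydroxy-6-methoxybenzaldehyde | COc1cc(OCc2ccccc2)c(Br)c(O)c1C=O | intermediate
5 | 3-(benzyloxy)-2-bromo-6-formyl-5-methoxyphenyl ethyl carbonate | CCOC(=O)Oc1c(Br)c(OCc2ccccc2)cc(OC)c1C=O | intermediate (not isolated)
6 | 3-(benzyloxy)-2-bromo-5-methoxy-6-methylphenol | COc1cc(OCc2ccccc2)c(Br)c(O)c1C | intermediate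
7 | 3-(benzyloxy)-2-bromo-4-[(dimethylamino)methyl]-5-methoxy-6-methylphenol | COc1c(CN(C)C)c(OCc2ccccc2)c(Br)c(O)c1C | intermediate
8 | [3-(benzyloxy)-2-bromo-4-[(dimethylamino)methyl]-5-methoxy-6-methylphenoxy]trimethylsilane | COc1c(CN(C)C)c(OCc2ccccc2)c(Br)c(O[Si](C)(C)C)c1C | intermediate (not isolated)
9 | lithium 3-(benzyloxy)-4-[(dimethylamino)methyl]-5-methoxy-6-methyl-2-(trimethylsilyl)phenolate | [Li+].COc1c(CN(C)C)c(OCc2ccccc2)c([Si](C)(C)C)c([O-])c1C | intermediate (not isolated)
10 | 3-(benzyloxy)-4-[(dimethylamino)methyl]-5-methoxy-6-methyl-2-(trimethylsilyl)phenyl trifluoromethanesulfonate | COc1c(CN(C)C)c(OCc2ccccc2)c([Si](C)(C)C)c(OS(=O)(=O)C(F)(F)F)c1C | intermediate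
11 | 3-(benzyloxy)-4-(chloromethyl)-5-methoxy-6-methyl-2-(trimethylsilyl)phenyl trifluoromethanesulfonate | COc1c(CCl)c(OCc2ccccc2)c([Si](C)(C)C)c(OS(=O)(=O)C(F)(F)F)c1C | intermediate
12 | kaempferide | COc1ccc(cc1)-c1oc2cc(O)cc(O)c2c(=O)c1O | starting material
13 | 3,5,7-tris(benzyloxy)-2-(4-methoxyphenyl)-4H-chromen-4-one | COc1ccc(cc1)-c1oc2cc(OCc3ccccc3)cc(OCc4ccccc4)c2c(=O)c1OCc5ccccc5 | intermediate
14 | 3,5,7-tris(benzyloxy)-8-iodo-2-(4-methoxyphenyl)-4H-chromen-4-one | COc1ccc(cc1)-c1oc2c(I)c(OCc3ccccc3)cc(OCc4ccccc4)c2c(=O)c1OCc5ccccc5 | intermediate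
15 | phloretic acid | OC(=O)CCc1ccc(O)cc1 | starting material
16 | 3-[4-(benzyloxy)phenyl]propanoic acid | OC(=O)CCc1ccc(OCc2ccccc2)cc1 | intermediate
17 | {[2-(benzyloxy)-6-methoxy-5-methyl-4-(trifluoromethanesulfonyloxy)-3-(trimethylsilyl)phenyl]methyl}zinc chloride | COc1c(C[Zn]Cl)c(OCc2ccccc2)c([Si](C)(C)C)c(OS(=O)(=O)C(F)(F)F)c1C | intermediate (not isolated)
18 | 3-(benzyloxy)-5-methoxy-6-methyl-4-{[3,5,7-tris(benzyloxy)-2-(4-methoxyphenyl)-4-oxo-4H-chromen-8-yl]methyl}-2-(trimethylsilyl)phenyl trifluoromethanesulfonate | COc1ccc(cc1)-c1oc2c(Cc3c(OC)c(C)c(OS(=O)(=O)C(F)(F)F)c([Si](C)(C)C)c3OCc6ccccc6)c(OCc4ccccc4)cc(OCc5ccccc5)c2c(=O)c1OCc7ccccc7 | intermediate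
19 | aryne from 18 (triple bond D1≡D6; D2 OBn, D3 CH2–flavonol, D4 OMe, D5 CH3) | COc1ccc(cc1)-c1oc2c(CC3=C(OCc6ccccc6)C#CC(C)=C3OC)c(OCc4ccccc4)cc(OCc5ccccc5)c2c(=O)c1OCc7ccccc7 | intermediate (not isolated)
20 | 1-{2-(benzyloxy)-6-hydroxy-4-methoxy-5-methyl-3-{[3,5,7-tris(benzyloxy)-2-(4-methoxyphenyl)-4-oxo-4H-chromen-8-yl]methyl}phenyl}-3-[4-(benzyloxy)phenyl]propan-1-one | COc1ccc(cc1)-c1oc2c(Cc3c(OC)c(C)c(O)c(C(=O)CCc8ccc(OCc9ccccc9)cc8)c3OCc6ccccc6)c(OCc4ccccc4)cc(OCc5ccccc5)c2c(=O)c1OCc7ccccc7 | intermediate
21 | 4'''-hydroxytrianguletin | COc1ccc(-c2oc3c(Cc4c(O)c(C(=O)CCc5ccc(O)cc5)c(O)c(C)c4OC)c(O)cc(O)c3c(=O)c2O)cc1 | target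

**Count and risks**
Total steps: 13. Longest linear sequence: 10 steps (steps 1–7, 11, 12, 13).

Most likely to fail, in this order:

1. Step 12. The D1 aryl anion may be protonated before it reaches the ester carbonyl, so that the reaction stops at O-arylation, and crowding around the pentasubstituted aryne may slow the acyl transfer further. The fallback makes the two bonds separately and sets out from 18 and 16. With CsF in MeCN at 25 °C, conditions under which arynes are known simply to O-arylate carboxylic acids, the aryl ester 3-(benzyloxy)-5-methoxy-6-methyl-4-{[3,5,7-tris(benzyloxy)-2-(4-methoxyphenyl)-4-oxo-4H-chromen-8-yl]methyl}phenyl 3-[4-(benzyloxy)phenyl]propanoate F1 should form. Hydrogenolysis (H2, 10% Pd/C, THF/MeOH) would then give 3-hydroxy-5-methoxy-6-methyl-4-{[3,5,7-trihydroxy-2-(4-methoxyphenyl)-4-oxo-4H-chromen-8-yl]methyl}phenyl 3-(4-hydroxyphenyl)propanoate F2. A Fries rearrangement (BF3·OEt2, 1,4-dioxane, 70 °C) would move the acyl group to D1, the only free carbon of ring D and ortho to the ester oxygen, while the boron chelates at the 4-carbonyl deactivate ring A. The route is rejoined at 21. This fallback does not repair a loss of aryne regiocontrol.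

2. Step 11. Zinc insertion into the very electron-rich benzylic chloride may be accompanied by Wurtz-type homocoupling, and coupling at the doubly ortho-flanked C8 may be slow enough for oxidative addition into the aryl triflate to compete. The fallback reverses the polarity and sets out from 14. Miyaura borylation (B2pin2, PdCl2(dppf), KOAc, dioxane, 80 °C) would give 3,5,7-tris(benzyloxy)-2-(4-methoxyphenyl)-8-(4,4,5,5-tetramethyl-1,3,2-dioxaborolan-2-yl)-4H-chromen-4-one F3. Suzuki–Miyaura coupling of F3 with benzylic chloride 11 (PdCl2(dppf), K3PO4, THF/H2O, 60 °C; a fluoride-free base is essential) would return to 18.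

3. Step 5. Aminomethylation at the crowded para carbon may stall at reversible O-attack, or the product may lose the amine by retro-Mannich cleavage on work-up. The fallback sets out from 6. Vilsmeier–Haack formylation (POCl3, DMF, 0 °C to 50 °C; then aq. NaOAc) at the only free ring position would give 2-(benzyloxy)-3-bromo-4-hydroxy-6-methoxy-5-methylbenzaldehyde F4. Reductive amination of F4 (Me2NH, NaBH(OAc)3, 1,2-dichloroethane, rt) would return to 7.

**Further compounds**
F1 | step 12 | 3-(benzyloxy)-5-methoxy-6-methyl-4-{[3,5,7-tris(benzyloxy)-2-(4-methoxyphenyl)-4-oxo-4H-chromen-8-yl]methyl}phenyl 3-[4-(benzyloxy)phenyl]propanoate | COc1ccc(cc1)-c1oc2c(Cc3c(OC)c(C)c(OC(=O)CCc8ccc(OCc9ccccc9)cc8)cc3OCc6ccccc6)c(OCc4ccccc4)cc(OCc5ccccc5)c2c(=O)c1OCc7ccccc7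
F2 | step 12 | 3-hydroxy-5-methoxy-6-methyl-4-{[3,5,7-trihydroxy-2-(4-methoxyphenyl)-4-oxo-4H-chromen-8-yl]methyl}phenyl 3-(4-hydroxyphenyl)propanoate | COc1ccc(cc1)-c1oc2c(Cc3c(OC)c(C)c(OC(=O)CCc4ccc(O)cc4)cc3O)c(O)cc(O)c2c(=O)c1O
F3 | step 11 | 3,5,7-tris(benzyloxy)-2-(4-methoxyphenyl)-8-(4,4,5,5-tetramethyl-1,3,2-dioxaborolan-2-yl)-4H-chromen-4-one | COc1ccc(cc1)-c1oc2c(B3OC(C)(C)C(C)(C)O3)c(OCc4ccccc4)cc(OCc5ccccc5)c2c(=O)c1OCc7ccccc7
F4 | step 5 | 2-(benzyloxy)-3-bromo-4-hydroxy-6-methoxy-5-methylbenzaldehyde | COc1c(C=O)c(OCc2ccccc2)c(Br)c(O)c1C
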